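The readings are simulated for substances that don't exist.

A small charge of free catalyst, 1.0 mM against 0.10 M of substrate and 0.180 M of reagent, is working in this flask, and we want to know where it stands at 2.0 d.

- winter: substrate 0.10 M; reagent 0.18 M; free catalyst 1 mM; the very flask that is asked about, followed so far
- flask: substrate 0.10 M; reagent 0.180 M; free catalyst 1.0 mM; time 2.0 d

winter run (percent of the substrate charged)

| time / h | substrate / % | product / % |
|---|---|---|
| 1.50 | 99.0 | 1.1 |
| 3.00 | 97.6 | 1.4 |
| 5.00 | 96.8 | 3.1 |
| 10.0 | 93.8 | 5.2 |
| 20.0 | 88.1 | 10.5 |

(scatter of a reading: 0.3 percentage points)

- the earlier runs do not show how much of reagent is bound; that part of a forecast is a guess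

- part of the substrate that has reacted at 2.0 d
- share of the unused reagent that is free and not bound as idle adduct, at 2.0 d

We reckon with the fraction of substrate left, not the fraction made, since for a first-order loss its logarithm falls in step with time. The reading at 20.0 h leaves 88.1%, which gives a pseudo-first-order constant of 0.00633 /h; the reading at 10.0 h gives 0.00640 /h, the same within the scatter. Dividing by the catalyst charge gives the catalyst constant, the fall in the logarithm of the fraction left per hour and per mole of catalyst charged per litre: 6.33 /M/h. Multiplied by 1.0 mM and 2.0 d, it gives an exponent of 0.304, so 73.8% would be left.

The weak link is that this holds [reagent] at its early level. If the rate follows [reagent] and reagent goes mole for mole with substrate, the mean [reagent] over the whole time stands at 0.959 of its mean over the first 20.0 h. Scaling the exponent by that factor leaves 74.7%, and we commit to 25.3% reacted. The runs do not show bound reagent, so we reckon no free share.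

The forecast stands at 25% reacted and 90% free, and of the second it says “This is a guess: mostly free, with a wide range”.

The flask gives 24.9% reacted and 89.4% free.

    substrate + free catalyst ⇌ catalyst intermediate A (K = 41.0 /M, k = 0.0140 /M/s)
    catalyst intermediate A ⇌ catalyst intermediate B (K = 2.00, k = 0.00140 /s)
    reagent + catalyst intermediate B ⇌ catalyst intermediate C (K = 7.40 /M, k = 0.00840 /M/s)
    catalyst intermediate C ⇌ catalyst intermediate D (K = 1.80, k = 0.00170 /s)
    catalyst intermediate D → released group + catalyst intermediate E (k = 0.0590 /s)
    catalyst intermediate E ⇌ free catalyst + product (K = 0.0570 M, k = 4.20 × 10⁻⁴ /s)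
    reagent + released group ⇌ idle adduct, settled at all times (K = 15.0 /M)

At 2.00 d the flask keeps 75% of its substrate against our 74.7%, so the catalyst constant of 6.33 /M/h carries over. The time allowed is the main reason this flask stands at 24.9% reacted: the same flask left ten times as long reaches 97.1%, a difference of 72 percentage points. For the neighbour charged with 0.0025 M of free catalyst, over the same time, we reckon from the catalyst constant, without the reagent scaling, an exponent of 0.760, which leaves 46.8%, and that flask holds 47% of its substrate.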